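The ε-lactone ring (O–C16–C15–C14–C1–C2–C3; briarellin numbering) is cut at C14–C15 and C1–C2. C15 is α to the lactone carbonyl, C2 carries the later ether oxygen, and C14–C1 is an edge of cyclohexane ring A. The key step is a one-pot (5+2) Michael/aldol annulation: the α-sulfonylpropanoate ester of an α-hydroxy aldehyde (C15 donor, C2 aldehyde, C3 stereocentre in place) adds to an (R)-6-silyloxy-6-methylcyclohex-2-enone (C10 ketone, C1=C14 alkene), and the ketone enolate then closes onto the aldehyde. This builds the trans-fused lactone and sets C14, C1 and C2; C10 is later homologated to C9 to close the tetrahydrofuran and oxonene rings.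

Key step: step 12

Numbering used for locants written C1–C17: C1 and C10 are the ring-A carbons shared with the tetrahydrofuran, C2 and C9 the ether carbons, C3 the quaternary lactone carbinol, C4–C8 the oxonene chain (C6=C7), C11 the acetoxy carbon, C12 and C13 ring-A methylenes, C14 the ring-A carbon bearing C15, C16 the lactone carbonyl.
Remark: the sulfonyl-bearing C15 is carried as an inconsequential epimer mixture in 14–22 and C9 is a mixture in 19–21, so these centres are left undefined in those SMILES.

Step 1
Reactants: 1 2-methylcyclohexan-1-one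
Product: 2 tert-butyldimethyl[(2-methylcyclohex-1-en-1-yl)oxy]silane
Conditions: TBSCl, NaI, Et3N, MeCN, 60 °C
Reagents that add atoms: tert-butyldimethylsilyl chloride CC(C)(C)[Si](C)(C)Cl
Why: Silyl enol ether formation under equilibrating conditions (silyl iodide made in situ) should favour the tetrasubstituted enol ether, the minor regioisomer being removed by distillation.

Step 2
Reactants: 2 tert-butyldimethyl[(2-methylcyclohex-1-en-1-yl)oxy]silane
Product: 4 (2R)-2-hydroxy-2-methylcyclohexan-1-one, via silyloxy epoxide 3 (not isolated)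
Conditions: Shi fructose-derived ketone catalyst (enantiomer giving the R series), KHSO5 (Oxone), K2CO3, MeCN/dimethoxymethane/aq. buffer, 0 °C; aq. work-up
Reagents that add atoms: potassium peroxymonosulfate [K+].[O-]S(=O)(=O)OO
Why: Shi asymmetric epoxidation of the silyl enol ether by the chiral dioxirane and hydrolytic collapse of epoxide 3 should give the tertiary α-hydroxy ketone, the catalyst selecting the enol ether face and so setting C11.

Step 3
Reactants: 4 (2R)-2-hydroxy-2-methylcyclohexan-1-one
Product: 5 (2R)-2-(tert-butyldimethylsilyloxy)-2-methylcyclohexan-1-one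
Conditions: TBSOTf, 2,6-lutidine, CH2Cl2, 0 °C to rt
Reagents that add atoms: tert-butyldimethylsilyl triflate CC(C)(C)[Si](C)(C)OS(=O)(=O)C(F)(F)F
Why: Silylation of the hindered tertiary alcohol with the silyl triflate should proceed without touching the stereocentre.

Step 4
Reactants: 5 (2R)-2-(tert-butyldimethylsilyloxy)-2-methylcyclohexan-1-one
Product: 6 (6R)-6-(tert-butyldimethylsilyloxy)-6-methylcyclohex-2-en-1-one
Conditions: IBX, DMSO/toluene, 70 °C
Reagents that add atoms: none
Why: IBX dehydrogenation through the enol should give the enone; only C6 of the ketone carries α-hydrogens, so the alkene forms away from the quaternary centre.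

Step 5
Reactants: 7 (R)-lactic acid
Product: 8 (2R,5R)-2-tert-butyl-5-methyl-1,3-dioxolan-4-one
Conditions: t-BuCHO, TsOH (cat.), pentane, reflux with water separator; recrystallisation
Reagents that add atoms: pivalaldehyde CC(C)(C)C=O
Why: Acid-catalysed acetalisation under thermodynamic control should give the cis dioxolanone (self-regeneration of stereocentres), the acetal carbon being set by the lactate centre.

Step 6
Reactants: 8 (2R,5R)-2-tert-butyl-5-methyl-1,3-dioxolan-4-one
Product: 9 (2R,5S)-5-(but-3-en-1-yl)-2-tert-butyl-5-methyl-1,3-dioxolan-4-one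
Conditions: LiN(i-Pr)2, THF, −78 °C; 4-iodobut-1-ene, DMPU, −78 to −30 °C
Reagents that add atoms: 4-iodobut-1-ene C=CCCI
Why: Alkylation of the lithium enolate anti to the tert-butyl group should create the quaternary centre (later C3) with overall retention.

Step 7
Reactants: 9 (2R,5S)-5-(but-3-en-1-yl)-2-tert-butyl-5-methyl-1,3-dioxolan-4-one
Product: 10 (2S)-2-methylhex-5-ene-1,2-diol
Conditions: LiAlH4, Et2O, 0 °C to rt; aq. work-up
Reagents that add atoms: none
Why: Hydride reduction of the acetal-type lactone should release the diol and the auxiliary as neopentyl alcohol without touching the quaternary centre.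

Step 8
Reactants: 10 (2S)-2-methylhex-5-ene-1,2-diol
Product: 11 (2S)-2-methyl-1-(triethylsilyloxy)hex-5-en-2-ol
Conditions: Et3SiCl, imidazole, CH2Cl2, −40 °C
Reagents that add atoms: chlorotriethylsilane CC[Si](CC)(CC)Cl
Why: Silylation should be chemoselective for the primary hydroxyl in the presence of the tertiary one.

Step 9
Reactants: 12 2-bromopropanoic acid
Product: 13 2-(phenylsulfonyl)propanoic acid
Conditions: PhSO2Na, NaHCO3, H2O/EtOH, 80 °C; then aq. HCl
Reagents that add atoms: sodium benzenesulfinate [Na+].[O-]S(=O)c1ccccc1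
Why: SN2 displacement of the α-bromide by the sulfinate sulfur should give the racemic α-sulfonyl acid, whose stereocentre is erased later.

Step 10
Reactants: 11 (2S)-2-methyl-1-(triethylsilyloxy)hex-5-en-2-ol; 13 2-(phenylsulfonyl)propanoic acid
Product: 14 (2S)-2-methyl-1-(triethylsilyloxy)hex-5-en-2-yl 2-(phenylsulfonyl)propanoate
Conditions: DCC, DMAP (cat.), CH2Cl2, 0 °C to rt
Reagents that add atoms: none
Why: Steglich esterification (carbodiimide activation, probably through the sulfonylketene) should acylate the tertiary alcohol.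

Step 11
Reactants: 14 (2S)-2-methyl-1-(triethylsilyloxy)hex-5-en-2-yl 2-(phenylsulfonyl)propanoate
Product: 15 (2S)-2-methyl-1-oxohex-5-en-2-yl 2-(phenylsulfonyl)propanoate
Conditions: (COCl)2, DMSO, CH2Cl2, −78 to −30 °C; then Et3N
Reagents that add atoms: none
Why: Swern conditions oxidise a primary triethylsilyl ether directly to the aldehyde, so no free hydroxyl next to the tertiary ester is exposed to acyl migration.

Step 12
Reactants: 6 (6R)-6-(tert-butyldimethylsilyloxy)-6-methylcyclohex-2-en-1-one; 15 (2S)-2-methyl-1-oxohex-5-en-2-yl 2-(phenylsulfonyl)propanoate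
Product: 18 trans-fused keto lactone (C2 triethylsilyl ether), via Michael adduct 16 (not isolated), via lithium aldolate 17 (not isolated)
Conditions: Cs2CO3 (0.2 equiv), THF, 0 °C to rt; then LiN(SiMe3)2, −78 to −40 °C; then Et3SiOTf, 2,6-lutidine, −78 °C
Reagents that add atoms: triethylsilyl triflate CC[Si](CC)(CC)OS(=O)(=O)C(F)(F)F
Why: Cs2CO3 deprotonates only the sulfonyl ester C15–H of 15 and the soft carbanion adds in a Michael reaction to C14 of enone 6 to give 16 (C14–C15 bond); LiN(SiMe3)2 then forms the C10/C1 lithium enolate (C1 is the only enolisable position), which attacks the tethered C2 aldehyde in an intramolecular aldol reaction (C1–C2 bond), and aldolate 17 is capped as its triethylsilyl ether. The sequence is a Michael-initiated ring closure, that is a Michael/aldol (5+2) annulation of a tethered donor–acceptor reagent onto a cyclohexenone, both halves being standard reaction types. The ε-lactone closes by a 7-(enolexo)-exo-trig aldol addition, whereas attack of the sulfonyl ester anion on its own aldehyde would be a Baldwin-disfavoured 5-(enolendo)-exo-trig closure and is reversible. C14 should be set by axial attack on the half-chair of 6 that has the C11 silyloxy group pseudoaxial, anti to that group and therefore cis to the C11 methyl; C1 and C2 should be set under chelated Zimmerman–Traxler control, the cyclic E enolate giving the anti aldol, and warming to −40 °C lets the aldolates equilibrate by retro-aldol/aldol to the trans-fused ring with the C2 oxygen equatorial; C15 forms as an epimer mixture that step 16 erases. The step needs 1,4- rather than 1,2-addition and no acyl shift from the C3 oxygen to the new C2 oxygen: the soft sulfonyl-stabilised donor should secure the first, and chelation of the lithium aldolate to the C10 ketone together with cold silylation the second.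

Step 13
Reactants: 18 trans-fused keto lactone (C2 triethylsilyl ether)
Product: 19 C10 methoxymethylene enol ether
Conditions: Ph3P(CH2OMe)Cl, KN(SiMe3)2, THF, 0 to 45 °C
Reagents that add atoms: (methoxymethyl)triphenylphosphonium chloride COC[P+](c1ccccc1)(c1ccccc1)c1ccccc1.[Cl-]
Why: Wittig reaction of the C10 ketone with the methoxymethylene ylide should add C9 as an enol ether (E/Z mixture), the quaternary C15 leaving the lactone without α-hydrogens.

Step 14
Reactants: 19 C10 methoxymethylene enol ether
Product: 21 cis-fused cyclic methyl acetal (C9 anomers), via hydroxy enol ether 20 (not isolated)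
Conditions: CSA (cat.), MeOH/CH2Cl2, 0 °C to rt
Reagents that add atoms: none
Why: Acid-catalysed methanolysis frees the C2 hydroxyl, which adds to the protonated enol ether (C9 oxocarbenium ion) to close the five-membered acetal; C10 can equilibrate through the enol ether and should settle in the cis-fused bicycle.

Step 15
Reactants: 21 cis-fused cyclic methyl acetal (C9 anomers)
Product: 22 C9-methallyl tetrahydrofuran
Conditions: 2-methylallyltrimethylsilane, BF3·OEt2, CH2Cl2, −78 to −40 °C
Reagents that add atoms: 2-methylallyltrimethylsilane CC(=C)C[Si](C)(C)C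
Why: Hosomi–Sakurai allylation of the C9 oxocarbenium ion by inside attack on the envelope from the convex face anti to ring A should place C8 cis to C3 (2,5-cis tetrahydrofuran) and set C9.

Step 16
Reactants: 22 C9-methallyl tetrahydrofuran
Product: 24 desulfonylated lactone (C15–H), via samarium enolate 23 (not isolated)
Conditions: SmI2, THF/MeOH, −78 °C
Reagents that add atoms: none
Why: Reductive desulfonylation by divalent samarium gives lactone enolate 23, and kinetic protonation by methanol at C15 on the face anti to C1 should give the C15 configuration of the target.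

Step 17
Reactants: 24 desulfonylated lactone (C15–H)
Product: 25 tetracyclic oxonene (C11 silyl ether)
Conditions: second-generation Grubbs catalyst (10 mol%), CH2Cl2 (2 mM), 40 °C
Reagents that add atoms: none
Why: Ring-closing metathesis of the butenyl and methallyl groups held cis on the tetrahydrofuran should close the oxonene, whose ring size allows only the Z trisubstituted alkene.

Step 18
Reactants: 25 tetracyclic oxonene (C11 silyl ether)
Product: 26 C11 tertiary alcohol
Conditions: HF·pyridine, THF, 0 °C to rt
Reagents that add atoms: none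
Why: Fluoride cleavage of the tertiary silyl ether under mildly acidic conditions should leave the lactone and its α-centre untouched.

Step 19
Reactants: 26 C11 tertiary alcohol
Product: 27 target acetate
Conditions: Ac2O, Sc(OTf)3 (cat.), MeCN, −20 °C
Reagents that add atoms: acetic anhydride CC(=O)OC(C)=O
Why: Lewis-acid-catalysed acetylation of the hindered tertiary alcohol with the anhydride should complete the target without affecting any stereocentre.

Compound list
1 | 2-methylcyclohexan-1-one (racemic) | CC1CCCCC1=O | starting material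
2 | tert-butyldimethyl[(2-methylcyclohex-1-en-1-yl)oxy]silane | CC1=C(O[Si](C)(C)C(C)(C)C)CCCC1 | intermediate
3 | (1R,6R)-6-(tert-butyldimethylsilyloxy)-1-methyl-7-oxabicyclo[4.1.0]heptane (silyloxy epoxide, not isolated) | O1[C@]2(C)CCCC[C@]12O[Si](C)(C)C(C)(C)C | intermediate
4 | (2R)-2-hydroxy-2-methylcyclohexan-1-one | O[C@]1(C)CCCCC1=O | intermediate
5 | (2R)-2-(tert-butyldimethylsilyloxy)-2-methylcyclohexan-1-one | CC(C)(C)[Si](C)(C)O[C@]1(C)CCCCC1=O | intermediate
6 | (6R)-6-(tert-butyldimethylsilyloxy)-6-methylcyclohex-2-en-1-one | CC(C)(C)[Si](C)(C)O[C@]1(C)CCC=CC1=O | intermediate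
7 | (R)-lactic acid, (2R)-2-hydroxypropanoic acid | C[C@@H](O)C(=O)O | starting material
8 | (2R,5R)-2-tert-butyl-5-methyl-1,3-dioxolan-4-one (cis) | C[C@H]1O[C@@H](C(C)(C)C)OC1=O | intermediate
9 | (2R,5S)-5-(but-3-en-1-yl)-2-tert-butyl-5-methyl-1,3-dioxolan-4-one | C=CCC[C@]1(C)O[C@@H](C(C)(C)C)OC1=O | intermediate
10 | (2S)-2-methylhex-5-ene-1,2-diol | C=CCC[C@](CO)(C)O | intermediate
11 | (2S)-2-methyl-1-(triethylsilyloxy)hex-5-en-2-ol | C=CCC[C@](CO[Si](CC)(CC)CC)(C)O | intermediate
12 | 2-bromopropanoic acid (racemic) | CC(Br)C(=O)O | starting material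
13 | 2-(phenylsulfonyl)propanoic acid (racemic) | CC(C(=O)O)S(=O)(=O)c1ccccc1 | intermediate
14 | (2S)-2-methyl-1-(triethylsilyloxy)hex-5-en-2-yl 2-(phenylsulfonyl)propanoate (epimers at the sulfonyl carbon) | C=CCC[C@](CO[Si](CC)(CC)CC)(C)OC(=O)C(C)S(=O)(=O)c1ccccc1 | intermediate
15 | (2S)-2-methyl-1-oxohex-5-en-2-yl 2-(phenylsulfonyl)propanoate (epimers at the sulfonyl carbon) | C=CCC[C@](C=O)(C)OC(=O)C(C)S(=O)(=O)c1ccccc1 | intermediate
16 | Michael adduct (not isolated): (2S)-2-methyl-1-oxohex-5-en-2-yl 2-[(1R,4R)-4-(tert-butyldimethylsilyloxy)-4-methyl-3-oxocyclohexyl]-2-(phenylsulfonyl)propanoate (C15 epimers) | CC(C)(C)[Si](C)(C)O[C@]1(C)CC[C@H](CC1=O)C(C)(S(=O)(=O)c1ccccc1)C(=O)O[C@@](C)(CCC=C)C=O | intermediate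
17 | lithium aldolate (not isolated): lithium C2 alkoxide of the trans-fused keto lactone, configuration as in 18 | CC(C)(C)[Si](C)(C)O[C@]1(C)CC[C@@H]2[C@@H](C1=O)[C@H]([O-])[C@](C)(CCC=C)OC(=O)C2(C)S(=O)(=O)c1ccccc1.[Li+] | intermediate
18 | trans-fused keto lactone: ring-A cyclohexanone (C10 ketone; C11 methyl and OTBS) fused at C1–C14 to the ε-lactone (C2 OTES; C3 methyl and but-3-enyl; C15 methyl and phenylsulfonyl); C1, C2, C3, C11 and C14 as in 27 | CC(C)(C)[Si](C)(C)O[C@]1(C)CC[C@@H]2[C@@H](C1=O)[C@H](O[Si](CC)(CC)CC)[C@](C)(CCC=C)OC(=O)C2(C)S(=O)(=O)c1ccccc1 | intermediate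
19 | C10 methoxymethylene enol ether of 18 (E/Z mixture) | CC(C)(C)[Si](C)(C)O[C@]1(C)CC[C@@H]2[C@@H](C1=COC)[C@H](O[Si](CC)(CC)CC)[C@](C)(CCC=C)OC(=O)C2(C)S(=O)(=O)c1ccccc1 | intermediate
20 | hydroxy enol ether (not isolated): 19 with free C2 hydroxyl | CC(C)(C)[Si](C)(C)O[C@]1(C)CC[C@@H]2[C@@H](C1=COC)[C@H](O)[C@](C)(CCC=C)OC(=O)C2(C)S(=O)(=O)c1ccccc1 | intermediate
21 | cis-fused cyclic methyl acetal: tetrahydrofuran C2–O–C9(OMe)–C10–C1 fused to ring A and to the lactone; C10 as in 27; C9 anomers | CC(C)(C)[Si](C)(C)O[C@]1(C)CC[C@@H]2[C@H]3[C@@H]1C(OC)O[C@@H]3[C@](C)(CCC=C)OC(=O)C2(C)S(=O)(=O)c1ccccc1 | intermediate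
22 | C9-methallyl tetrahydrofuran: 21 with 2-methylprop-2-enyl in place of methoxy at C9, C9 as in 27 | CC(C)(C)[Si](C)(C)O[C@]1(C)CC[C@@H]2[C@H]3[C@@H]1[C@H](CC(C)=C)O[C@@H]3[C@](C)(CCC=C)OC(=O)C2(C)S(=O)(=O)c1ccccc1 | intermediate
23 | samarium enolate (not isolated): C15=C16 lactone enolate of 22 after loss of sulfinate, trivalent samarium counter-ion | CC(C)(C)[Si](C)(C)O[C@]1(C)CC[C@@H]2[C@H]3[C@@H]1[C@H](CC(C)=C)O[C@@H]3[C@](C)(CCC=C)OC([O-])=C2C.[Sm+3].[I-].[I-] | intermediate
24 | desulfonylated lactone: tricyclic lactone with C15–H (methyl as in 27), C3 but-3-enyl, C9 methallyl, C11 OTBS | CC(C)(C)[Si](C)(C)O[C@]1(C)CC[C@@H]2[C@H]3[C@@H]1[C@H](CC(C)=C)O[C@@H]3[C@](C)(CCC=C)OC(=O)[C@@H]2C | intermediate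
25 | tetracyclic oxonene: the tert-butyldimethylsilyl ether of 26, with the (6Z) C6=C7 alkene | CC(C)(C)[Si](C)(C)O[C@]1(C)CC[C@@H]2[C@H]3[C@@H]1[C@@H]1C/C(C)=C\CC[C@](C)(OC(=O)[C@@H]2C)[C@H]3O1 | intermediate
26 | C11 tertiary alcohol (deacetyl target) | O[C@]1(C)CC[C@@H]2[C@H]3[C@@H]1[C@@H]1C/C(C)=C\CC[C@](C)(OC(=O)[C@@H]2C)[C@H]3O1 | intermediate
27 | target: (1S,2S,3S,6Z,9S,10R,11R,14R,15R)-11-acetoxy C16→O3 ε-lactone with C2–O–C9 ether bridge (briarellin numbering) | CC(=O)O[C@]1(C)CC[C@@H]2[C@H]3[C@@H]1[C@@H]1C/C(C)=C\CC[C@](C)(OC(=O)[C@@H]2C)[C@H]3O1 | target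

Total step count: 19. Longest linear sequence: 14 steps (from 7 through steps 5–8 and 10–19).

Steps most likely to fail:

Step 12. The enolate of 16 may lose the sulfonyl ester again by retro-Michael reaction, the aldolate may shift the acyl group from the C3 oxygen to the C2 oxygen, or the Michael addition may show low facial selectivity. Fallback: the Michael stage is quenched and 16 is isolated. Enolisation with Cy2BCl and Et3N in Et2O at −78 °C should give the E enol borinate, which adds to the pendant aldehyde through a closed transition state without any free alkoxide. Oxidative work-up (H2O2, pH 7 buffer, MeOH) should give hydroxy ketone F1, and silylation (Et3SiOTf, 2,6-lutidine) returns to the route at 18.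

Step 13. The hindered ketone may be enolised by the ylide, with β-elimination of the C2 silyloxy group, instead of being olefinated. Fallback: setting out from 18, the sulfur ylide from Me3SI and KN(SiMe3)2 (Corey–Chaykovsky epoxidation) should give spiro-epoxide F2. MgBr2·OEt2 should then promote the Meinwald rearrangement to C10 aldehyde F3, and CSA in MeOH removes the silyl ether and closes the acetal, rejoining the route at 21.

Step 14. Ring closure may give the trans-fused acetal (wrong configuration at C10), or the freed C2 hydroxyl may take over the acyl group before the acetal closes. Fallback: setting out from 21 obtained as a C10 epimer mixture, TMSOTf and i-Pr2NEt eliminate methanol to give dihydrofuran F4 (C9=C10 enol ether). Kinetic protonation on the convex face with PPTS in MeOH at −20 °C re-adds methanol and should return cis-fused 21.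

Further compounds
F1 | step 12 | hydroxy ketone (free C2 alcohol of 18) | CC(C)(C)[Si](C)(C)O[C@]1(C)CC[C@@H]2[C@@H](C1=O)[C@H](O)[C@](C)(CCC=C)OC(=O)C2(C)S(=O)(=O)c1ccccc1
F2 | step 13 | spiro-epoxide at C10 of 18 | CC(C)(C)[Si](C)(C)O[C@]1(C)CC[C@@H]2[C@@H](C13CO3)[C@H](O[Si](CC)(CC)CC)[C@](C)(CCC=C)OC(=O)C2(C)S(=O)(=O)c1ccccc1
F3 | step 13 | C10 aldehyde (C9 formyl, C2 triethylsilyl ether) | CC(C)(C)[Si](C)(C)O[C@]1(C)CC[C@@H]2[C@@H](C1C=O)[C@H](O[Si](CC)(CC)CC)[C@](C)(CCC=C)OC(=O)C2(C)S(=O)(=O)c1ccccc1
F4 | step 14 | dihydrofuran (C9=C10 enol ether) | CC(C)(C)[Si](C)(C)O[C@]1(C)CC[C@@H]2[C@H]3C1=CO[C@@H]3[C@](C)(CCC=C)OC(=O)C2(C)S(=O)(=O)c1ccccc1
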